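**Retrosynthetic overview**

1. The target is fisetinidol-(4α→8)-[fisetinidol-(4β→6)]-catechin: all three units 2R,3S; the C-8-linked unit is 4S (3,4-trans) and the C-6-linked unit is 4R (3,4-cis). Both interflavanyl C-4–aryl bonds are cut at once, giving (+)-catechin and two equivalents of one C-4 electrophile, the quinone methide of leucofisetinidin.
2. The leucofisetinidin is generated in the coupling flask by hydride reduction of (+)-fustin (a dihydroflavonol 4-reductase mimic); its C-4 configuration is irrelevant.
3. Key ring-forming step: ring C of the fisetinidol unit (made once, used twice) is closed from a 2'-hydroxychalcone by one catalytic asymmetric oxa-Michael cyclisation/enolate hydroxylation. This merges the chalcone isomerase and flavanone 3-hydroxylase events and sets C-2 and C-3 together.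
4. The chalcone comes from a Claisen–Schmidt condensation of two catalogue benzyl ethers; benzyl is the only protecting group and is removed before the couplings.
5. Ring order: fisetinidol ring C (step 2) is the only ring constructed; the catechin rings are bought intact and no ring is formed after the interflavanyl bonds.

Which pseudo-enantiomer of the cinchona-derived catalyst delivers the (2R,3R) series is to be established on first running step 2. The configuration is checked at compound 6 against the rotation and CD of natural (+)-fustin.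

**Route**

Step 1
Reactants: 1 4'-benzyloxy-2'-hydroxyacetophenone; 2 3,4-bis(benzyloxy)benzaldehyde
Product: 3 (E)-2'-hydroxy-4',3,4-tris(benzyloxy)chalcone
Conditions: KOH (50% aq.), EtOH, rt, 48 h; then aq. HCl to pH 5; recrystallise
Reagents that add atoms: none
Why: Claisen–Schmidt (crossed aldol) condensation, in which the acetophenone enolate adds to the non-enolisable aldehyde and E1cB dehydration gives only the conjugated E-enone, the hydrogen-bonded 2'-OH and the benzyl ethers being inert to aqueous KOH; no stereocentre is formed.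

Step 2
Reactants: 3 (E)-2'-hydroxy-4',3,4-tris(benzyloxy)chalcone
Product: 5 (2R,3R)-7,3',4'-tri-O-benzylfustin, via flavanone enolate 4 (not isolated)
Conditions: N-(9-anthracenylmethyl)cinchonidinium or -cinchoninium chloride (10 mol%; the pseudo-enantiomer found to give (2R,3R)-5), 30% aq. H2O2 (3 equiv), KOH (0.3 equiv, 1 M aq.), toluene–CH2Cl2 4:1, −15 °C, N2, 16 h; recrystallise
Reagents that add atoms: hydrogen peroxide, OO
Why: Proposed new method: an enantioselective Algar–Flynn–Oyamada reaction in which the chalcone phenoxide, ion-paired with the chiral cinchona-derived cation (its C-9 OH hydrogen-bonded to the enone carbonyl), closes ring C by 6-endo oxa-Michael addition on one enone face (the chalcone isomerase event, setting C-2) and the enolate 4 is hydroxylated by H2O2 anti to the new 2-aryl group before retro-Michael racemisation can occur (the flavanone 3-hydroxylase event, setting C-3 trans); the closest known reactions are the racemic Algar–Flynn–Oyamada oxidation, which stops at trans-dihydroflavonols in the cold, cinchona ion-pairing catalysis of the 2'-hydroxychalcone-to-flavanone cyclisation, and cinchona phase-transfer epoxidation of chalcones with H2O2, and enantiopurity is upgraded by recrystallisation.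

Step 3
Reactants: 5 (2R,3R)-7,3',4'-tri-O-benzylfustin
Product: 6 (+)-fustin
Conditions: H2 (1 atm), Pd(OH)2/C, THF–MeOH 1:1, rt, 3 h
Reagents that add atoms: none
Why: Catalytic hydrogenolysis over heterogeneous Pd cleaves the three aryl benzyl ethers to toluene under neutral conditions, so the electron-rich C-4 ketone, the C-2–O bond and the base-sensitive C-2/C-3 stereocentres are left intact.

Step 4
Reactants: 6 (+)-fustin (2.6 equiv); 7 (+)-catechin (1 equiv)
Product: 11 fisetinidol-(4α→8)-[fisetinidol-(4β→6)]-catechin (CNP0289228.1), via mollisacacidin 8 (not isolated), via quinone methide 9 (not isolated), via biflavanoid 10 (not isolated)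
Conditions: NaBH4 (3 equiv per 6), EtOH–H2O 1:1, 0 °C→rt, 2 h, N2; then 7, HCl to 0.1 M, rt, 24–48 h, N2, dark; Sephadex LH-20 (EtOH), then reversed-phase HPLC
Reagents that add atoms: none
Why: NaBH4 reduces the C-4 ketone to the flavan-3,4-diol 8 (a dihydroflavonol 4-reductase mimic; the new C-4 centre is erased in the next event), 0.1 M HCl ionises the benzylic 4-OH to the 7-oxygen-stabilised cation/quinone methide 9, and two biomimetic Friedel–Crafts-type interflavanyl couplings (electrophilic aromatic substitution) follow on the far more nucleophilic phloroglucinol-type ring A of catechin — first at C-8 anti to the 3-OH of the electrophile (4α, 3,4-trans, giving 10), then at the flanked C-6 where facial selectivity is low and syn attack gives the required 4β (3,4-cis) unit alongside its separable 4α epimer — while C-2/C-3 of all three units are untouched and the resorcinol-type rings of the electrophile are too weakly nucleophilic to compete.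

**Compound list**

1 | 1-[4-(benzyloxy)-2-hydroxyphenyl]ethan-1-one (4'-benzyloxy-2'-hydroxyacetophenone) | CC(=O)c1ccc(OCc2ccccc2)cc1O | starting material
2 | 3,4-bis(benzyloxy)benzaldehyde | O=Cc1ccc(OCc2ccccc2)c(OCc2ccccc2)c1 | starting material
3 | (E)-1-[4-(benzyloxy)-2-hydroxyphenyl]-3-[3,4-bis(benzyloxy)phenyl]prop-2-en-1-one (tri-O-benzylbutein) | O=C(/C=C/c1ccc(OCc2ccccc2)c(OCc2ccccc2)c1)c1ccc(OCc2ccccc2)cc1O | intermediate
4 | (2S)-7-(benzyloxy)-2-[3,4-bis(benzyloxy)phenyl]-2H-chromen-4-olate (flavanone enolate, anion of the ion pair with the catalyst cation; 2-aryl α) | C(c1ccccc1)Oc1ccc2c(c1)O[C@H](c1ccc(OCc3ccccc3)c(OCc3ccccc3)c1)C=C2[O-] | intermediate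
5 | (2R,3R)-7-(benzyloxy)-2-[3,4-bis(benzyloxy)phenyl]-3-hydroxy-2,3-dihydro-4H-chromen-4-one (2,3-trans; 7,3',4'-tri-O-benzyl-(+)-fustin) | C(c1ccccc1)Oc1ccc2c(c1)O[C@H](c1ccc(OCc3ccccc3)c(OCc3ccccc3)c1)[C@@H](O)C2=O | intermediate
6 | (2R,3R)-2-(3,4-dihydroxyphenyl)-3,7-dihydroxy-2,3-dihydro-4H-chromen-4-one ((+)-fustin) | Oc1ccc2c(c1)O[C@H](c1ccc(O)c(O)c1)[C@@H](O)C2=O | intermediate
7 | (2R,3S)-2-(3,4-dihydroxyphenyl)-3,4-dihydro-2H-chromene-3,5,7-triol ((+)-catechin) | Oc1cc(O)c2c(c1)O[C@H](c1ccc(O)c(O)c1)[C@@H](O)C2 | starting material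
8 | (2R,3S,4R)-2-(3,4-dihydroxyphenyl)-3,4-dihydro-2H-chromene-3,4,7-triol ((+)-mollisacacidin; 2,3-trans-3,4-trans leucofisetinidin) | Oc1ccc2c(c1)O[C@H](c1ccc(O)c(O)c1)[C@@H](O)[C@@H]2O | intermediate
9 | (2R,3S)-2-(3,4-dihydroxyphenyl)-3-hydroxy-2,3-dihydro-7H-chromen-7-one (ring-A quinone methide, neutral form of the C-4 cation of 8) | O=C1C=CC2=C[C@H](O)[C@@H](c3ccc(O)c(O)c3)OC2=C1 | intermediate
10 | fisetinidol-(4α→8)-catechin: (2R,3S)-catechin carrying at C-8 a (2R,3S,4S)-fisetinidol-4-yl unit (2,3-trans-3,4-trans) | c1c(O)c2c(c([C@@H]3c4ccc(O)cc4O[C@H](c4ccc(O)c(O)c4)[C@H]3O)c1O)O[C@H](c1ccc(O)c(O)c1)[C@@H](O)C2 | intermediate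
11 | fisetinidol-(4α→8)-[fisetinidol-(4β→6)]-catechin: (2R,3S)-catechin carrying at C-8 a (2R,3S,4S)-fisetinidol-4-yl unit (3,4-trans) and at C-6 a (2R,3S,4R)-fisetinidol-4-yl unit (3,4-cis) | Oc1ccc2c(c1)O[C@H](c1ccc(O)c(O)c1)[C@@H](O)[C@H]2c1c(O)c2c(c([C@@H]3c4ccc(O)cc4O[C@H](c4ccc(O)c(O)c4)[C@H]3O)c1O)O[C@H](c1ccc(O)c(O)c1)[C@@H](O)C2 | target

**Totals and risks**

Total step count: 4.
Longest linear sequence: 4 steps (1/2 → 3 → 5 → 6 → 11); 7 enters in the last step.

Steps most likely to fail, in order of risk:

Step 2. The enantioselective cyclisation–hydroxylation is unprecedented. Likely failure modes are low ee (a competing epoxide pathway or reversible ring closure) and over-oxidation to the flavonol.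

Step 4. The one-pot gives a mixture of bi- and triflavanoids. Only part of the C-6 coupling is 4β, so a low isolated yield (of the order of 5–10%) and a demanding separation are expected. The fallback sets out from 6 and comes back to the route at 11, passing through isolated 8 and isolated 10. Compound 6 is reduced as before, but 8 is isolated (EtOAc extraction at pH 5). With BnSH in AcOH at rt, 8 gives the 4-benzylsulfanylfisetinidol F1 by sulfur capture of the C-4 cation; its C-4 epimer ratio is immaterial. F1 (1 equiv) is activated with AgBF4 in THF at 0 °C in the presence of excess 7 (4 equiv), and chromatography gives pure 10. A second AgBF4-mediated coupling of 10 with F1 (1.2 equiv) under the same neutral conditions gives 11 and its C-4 epimer at the new unit as the only two triflavanoids to separate. This replaces the Brønsted-acid one-pot by two stoichiometrically controlled couplings of a storable electrophile with a thiophilic Lewis acid.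

Step 3. Hydrogenolysis in the presence of the C-4 ketone may over-reduce at C-4 or stall on the poorly soluble partly debenzylated material. The fallback sets out from 5 and comes back to the route at 11. The ketone of 5 is reduced first (NaBH4, THF–MeOH, 0 °C) to the tri-O-benzyl flavan-3,4-diol F2. F2 (2.6 equiv) and free 7 are coupled with BF3·OEt2 in dioxane (0 °C→rt), the 7-benzyloxy group still stabilising the C-4 cation, to give the hexa-O-benzyl triflavanoid F3, which is separated from its isomers on silica at this less polar stage. Global hydrogenolysis of F3 (H2, Pd(OH)2/C, THF–MeOH), which no longer carries a ketone or a C-4 oxygen, gives 11.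

**Further compounds**

F1 | step 4 | (2R,3R,4R)-4-(benzylsulfanyl)-2-(3,4-dihydroxyphenyl)-3,4-dihydro-2H-chromene-3,7-diol (4α-benzylsulfanylfisetinidol) | Oc1ccc2c(c1)O[C@H](c1ccc(O)c(O)c1)[C@@H](O)[C@@H]2SCc1ccccc1
F2 | step 3 | (2R,3S,4R)-7-(benzyloxy)-2-[3,4-bis(benzyloxy)phenyl]-3,4-dihydro-2H-chromene-3,4-diol | C(c1ccccc1)Oc1ccc2c(c1)O[C@H](c1ccc(OCc3ccccc3)c(OCc3ccccc3)c1)[C@@H](O)[C@@H]2O
F3 | step 3 | hexa-O-benzyl triflavanoid (11 with the 7, 3' and 4' hydroxyls of both fisetinidol units as benzyl ethers; catechin unit free) | C(c1ccccc1)Oc1ccc2c(c1)O[C@H](c1ccc(OCc3ccccc3)c(OCc3ccccc3)c1)[C@@H](O)[C@H]2c1c(O)c2c(c([C@@H]3c4ccc(OCc5ccccc5)cc4O[C@H](c4ccc(OCc5ccccc5)c(OCc5ccccc5)c4)[C@H]3O)c1O)O[C@H](c1ccc(O)c(O)c1)[C@@H](O)C2
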